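At one temperature, the dawn, summer and winter flasks each turned substrate and partner into product under catalyst for 7.3 h; the dusk flask is to run as long.

| flask | substrate | partner | catalyst | time |
|---|---|---|---|---|
| dawn | 80.0 mM | 64.0 mM | 8.00 mM |  |
| summer | 48.0 mM | 32.0 mM | 8.00 mM |  |
| winter | 80.0 mM | 64.0 mM | 12.0 mM |  |
| dusk | 80.0 mM | 190 mM | 24.0 mM | 7.3 h |

- dawn run (time / h: [substrate] / mM): 0.29: 79.76; 0.50: 79.28; 0.85: 76.95; 1.5: 72.03; 2.5: 65.38; 4.3: 55.31; 7.3: 41.73
- summer run (time / h: [substrate] / mM): 0.29: 48.20; 0.50: 47.90; 0.85: 47.29; 1.5: 45.07; 2.5: 41.40; 4.3: 35.87; 7.3: 28.10
- winter run (time / h: [substrate] / mM): 0.29: 79.43; 0.50: 78.38; 0.85: 75.61; 1.5: 68.83; 2.5: 59.77; 4.3: 46.17; 7.3: 31.87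

(readings scatter by 0.2 mM)

- the exponent of [catalyst] in the starting rate at the charge of the dawn run (at the point where two percent of the substrate have become product)
- the summer run starts with 32.0 mM less of substrate and of partner than the dawn run, and with no product. Compared where both hold the same amount of substrate, once fifteen percent of what the summer run was charged with has turned into product, is the summer run faster, slower or alike (within a tenth)?
- substrate in the dusk run at 7.3 h, as a share of the substrate charged
- which of these the readings show (nothing beyond the main steps / the product speeds the reaction / the catalyst wakes slowly / the two partners rest in a complex)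

- Overall: substrate + partner -> product, with catalyst as catalyst.
- Constant volume, constant temperature.
- Bound and free are read together.
- An order is taken over about fifteen percent of the charge, up and down.

Read the dawn table from the top. It loses 0.828 mM h⁻¹ up to 0.29 h and a faster 7.57 mM h⁻¹ between 0.85 h and 1.5 h, a start that I read as catalyst waking slowly. So I count from the 2.5 h row onward.

Count turnovers next. By its last row, each catalyst in the dawn run has made 4.78 turnovers on average, and the dusk run needs 3.33 to clear its charge. But the dawn run loses a slower 4.53 mM h⁻¹ over its last interval, so I count differently. From the 2.5 h row to the last, the dawn run costs 308 M·s, the turnover price: [catalyst] times hours, divided by the natural logarithm of the ratio by which [substrate] falls.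

Now compare the tables. The dawn run pays 308 M·s at a last-row [substrate]/[partner] of 1.62, and the summer run pays 357 M·s at 2.32. A straight line through these two gives 335 M·s for the winter ratio of 2.01, and the winter table reads 330 M·s.

In the dawn, summer and winter charges partner is the limiting reagent, with substrate ahead by 0.0160 M in each. Between the dawn and summer runs, which both hold 8.00 mM of catalyst, equal [substrate] therefore means equal [partner], and I expect the two to be alike.

The dusk run spends 631 M·s of catalyst-time. Its ratio starts at 0.421 and falls, so my line prices it between 195 M·s and 224 M·s. That leaves my own share between 3.93 % and 5.98 %.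

The forecast gave, in the order asked, 0.7, alike, 11 % and the catalyst wakes slowly, on the ground that “After the lag, decay is nearly first order in substrate”. Its share amounts to a price of 286 M·s, higher than mine.

The flask gives, in the same order, 0.63, alike, 4.94 % and the catalyst wakes slowly.

    active catalyst + substrate → catalyst-substrate complex (18.97 M⁻¹ h⁻¹)
    catalyst-substrate complex + partner → product + active catalyst (50.76 M⁻¹ h⁻¹)
    catalyst + partner → active catalyst + partner (54.36 M⁻¹ h⁻¹)

The pace of the step from catalyst + partner to active catalyst + partner makes no difference worth reckoning to the dusk share. That share of 4.94 % amounts to a price of 210 M·s in the dusk run, lower than the 308 M·s of the dawn run. The winter run's price of 330 M·s reckons 5.29 h for halving its substrate, and the time stored for half its charge to become product is 5.44 h.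

(Readings and results were computed for an exercise, noise included.)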